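At late times the green run barely moves: starting material reads 56% at 2.00 h and 56% at 3.00 h, target 47% and 50%. What that stop means is in dispute for this flask, which is the green run carried on.

in all of them: starting material 0.050 M
- green: second substrate 0.025 M; free enzyme 5 µM; the very flask that is asked about, followed so far
- flask: second substrate 0.0250 M; free enzyme 5.0 µM; time 6.0 h

green run (percent of the starting material charged)

| time / h | starting material / % | target / % |
|---|---|---|
| 0.250 | 90 | 12 |
| 0.833 | 74 | 30 |
| 1.33 | 62 | 37 |
| 2.00 | 56 | 47 |
| 3.00 | 56 | 50 |

(readings scatter by 2 percentage points)

- part of the starting material that has reacted at 6.0 h
- share of free second substrate in free second substrate and idle adduct together, at 6.0 h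

- the earlier runs do not show how much of second substrate is bound; that part of a forecast is a guess

One chemist holds the charge view. Taking the reaction as one to one, second substrate is the limiting reagent, its charge being less than that of starting material, so conversion tops out at the starting [second substrate]/[starting material], a ceiling of 50.0%. The other holds the catalyst view: conversion is what 5.0 µM of enzyme has turned over, turnover has ceased, and the starting material reading gives 44.0% reacted, which stays. The charge view answers that target at 50% lies 6 percentage points above that figure, against a scatter of 2 points.

My own reckoning joins both views in one time. Target reads 30% at 0.833 h, and at that pace the flask reaches the ceiling in 1.39 h: the fill time, the ceiling divided by the target gained per hour up to that reading, a pace I take as proportional to the enzyme charged. It errs short, since target reads 37% at 1.33 h, below the 47.9% that pace gives. Still, it is shorter than 6.0 h, so I commit to conversion near the ceiling; for the share of free second substrate these readings give me nothing.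

The forecast takes the charge side: with second substrate at half the starting material, a one-to-one reaction “can reach only 50% conversion”; it expects 49% reacted and puts the share at 50% as a guess.

This flask gives 49.8% reacted and a share of 32.7%, 17 points under that guess.

    first complex → loaded enzyme + first product (k = 15.8 s⁻¹)
    second complex → free enzyme + target (k = 2.22 s⁻¹)
    starting material + free enzyme ⇌ first complex (K = 278 M⁻¹, k = 7420 M⁻¹ s⁻¹)
    second substrate + loaded enzyme ⇌ second complex (K = 72.0 M⁻¹, k = 2120 M⁻¹ s⁻¹)
    second substrate + first product ⇌ idle adduct, settled at all times (K = 83.0 M⁻¹)

At 6.0 h this flask holds 0.13% of its second substrate unbound against 50% of its starting material, and the half-life of second substrate by the forward binding to loaded enzyme alone, 1.1 min, is short against that time. The fill time of 1.39 h had room here, and the charge view stands. The catalyst view, taken as conversion set by the enzyme charged, has its region in the neighbour with 1.2 × 10⁻⁶ M of free enzyme: the fill time stretches to 5.78 h, about 6.0 h, and with a slackening pace that flask should stay below the ceiling. That neighbour gives 38.1%, with 10% of its second substrate still unbound.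

The runs come from a simulation from invented constants, and the scatter is random.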